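**Retrosynthetic overview**
1. 11 ⇒ 10: a single exchange step releases the cis-3,4-diol (from its phenylboronate) and the 4'-OH (from its acetate).
2. 10 ⇒ 3 + 7 + PhB(OH)2: formal [3+3] annulation. The C4–C4a bond forms by boron-templated hydroxyalkylation of the aldehyde, then the O1–C2 bond forms by 6-endo epoxide opening with inversion.
3. 7 ⇒ 6 ⇒ 4 + 5: organocatalytic epoxidation sets C2 and C3 absolutely, and a Wittig reaction builds the enal.
4. 3 ⇒ 1 + 2: prenylation comes first, so the A-ring partner is C2v-symmetric and the annulation has no regiochemical choice.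
5. Ring order: rings A and B are bought. A transient benzodioxaborin forms, then pyran ring C and a cis-fused dioxaborolane close in the same flask, and the dioxaborolane is removed last.

Assumption: "4β-ol" is read as drawn in the SMILES, that is (2R,3S,4S), 2,3-trans-3,4-cis. Flavan numbering is used for all bicyclic compounds.

**Step 1**
Reactants: 1 5-methoxyresorcinol (1.5 equiv); 2 prenol
Product: 3 5-methoxy-2-(3-methylbut-2-en-1-yl)benzene-1,3-diol
Conditions: acidic Al2O3, DCE, reflux
Reagents that add atoms: none
Why: Alumina-templated Friedel–Crafts ortho-allylation (the method used for 2-geranylresorcinols) brings the surface-bound phenol and the activated allylic alcohol together at the carbon flanked by both OH groups, giving the linear prenyl group and a C2v-symmetric arene whose two free ring positions and two OH groups are equivalent, with no stereocentre formed.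

**Step 2**
Reactants: 4 4-acetoxybenzaldehyde; 5 (triphenylphosphoranylidene)acetaldehyde
Product: 6 (E)-4-acetoxycinnamaldehyde
Conditions: toluene, 80 °C
Reagents that add atoms: none
Why: Wittig olefination with a stabilised formyl ylide gives the E-enal under neutral conditions that leave the aryl acetate untouched, with no stereocentre formed.

**Step 3**
Reactants: 6 (E)-4-acetoxycinnamaldehyde
Product: 7 (2R,3S)-3-(4-acetoxyphenyl)oxirane-2-carbaldehyde (trans)
Conditions: (R)-2-{bis[3,5-bis(trifluoromethyl)phenyl](trimethylsilyloxy)methyl}pyrrolidine (10 mol %), 35% aq H2O2 (1.3 equiv), CH2Cl2, rt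
Reagents that add atoms: hydrogen peroxide, OO
Why: In this Jørgensen iminium–enamine epoxidation (Weitz–Scheffer type) the CAr2(OTMS) group of the (R)-catalyst shields the Si face at Cβ of the E,s-trans iminium ion, so hydroperoxide adds to the Re face (sets 3S) and the enamine closes the trans-oxirane on the same face (sets 2R), while the acetate keeps the aryl epoxide from ionising.

**Step 4**
Reactants: 3 5-methoxy-2-prenylbenzene-1,3-diol; 7 (2R,3S)-3-(4-acetoxyphenyl)oxirane-2-carbaldehyde
Product: 10 (2R,3S,4S)-2-(4-acetoxyphenyl)-7-hydroxy-5-methoxy-8-prenylchroman-3,4-diyl phenylboronate (cis-fused dioxaborolane; 2-aryl trans to O3), via aryl phenylboronate half-ester 8 (not isolated), via epoxy-benzodioxaborin 9 (not isolated)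
Conditions: PhB(OH)2 (1.05 equiv), 4 Å MS, toluene, rt, 1 h; slow addition of 7 (1.0 equiv), EtCO2H (20 mol %), rt → 60 °C; chromatography, then recrystallisation (raises dr and ee)
Reagents that add atoms: phenylboronic acid, OB(O)c1ccccc1
Why: Proposed new method: half-ester 8 binds the aldehyde of 7 on boron and delivers its ortho carbon through a closed six-membered transition state (closest known reaction: the Nagata phenylboronic acid-templated ortho-hydroxyalkylation of phenols to 1,3,2-benzodioxaborins, which stops over-arylation), attacking anti to the epoxide C–O bond (polar Felkin–Anh, anti adduct = 3,4-cis) to set 4S in 9, after which acid-catalysed B–OAr exchange moves boron onto O4 and the epoxide oxygen and the freed phenol opens the activated benzylic C–O bond 6-endo-tet with inversion (oxirane 3S → C2 R, C3 untouched, as in known phenol/aryl-epoxide cyclisations to flavan-3-ols), so that the pyran and the dioxaborolane close together, and the strong cis preference of the five-membered boronate drains any 4-epimer through reversible ionisation of the electron-rich benzylic C4–O bond.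

**Step 5**
Reactants: 10 3,4-O-phenylboronate 4'-acetate
Product: 11 5-O-methyl-8-prenylafzelechin-4β-ol, (2R,3S,4S)
Conditions: HN(CH2CH2OH)2 (3 equiv), THF/i-PrOH, 0 °C → rt, Ar; filter; pH 6.5 phosphate wash; LH-20 gel chromatography
Reagents that add atoms: none
Why: Two known exchange reactions run side by side, namely transesterification of the boronate to the N→B-chelated diethanolamine adduct (which precipitates) and aminolysis of the aryl acetate, both close to neutral pH so that the acid-labile C4 carbinol, the prenyl group and all three stereocentres are untouched.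

**Compound list**
1 | 5-methoxyresorcinol | COc1cc(O)cc(O)c1 | starting material
2 | prenol (3-methylbut-2-en-1-ol) | CC(C)=CCO | starting material
3 | 5-methoxy-2-(3-methylbut-2-en-1-yl)benzene-1,3-diol | COc1cc(O)c(CC=C(C)C)c(O)c1 | intermediate
4 | 4-acetoxybenzaldehyde | CC(=O)Oc1ccc(C=O)cc1 | starting material
5 | (triphenylphosphoranylidene)acetaldehyde | O=CC=P(c1ccccc1)(c1ccccc1)c1ccccc1 | starting material
6 | (E)-4-acetoxycinnamaldehyde | CC(=O)Oc1ccc(/C=C/C=O)cc1 | intermediate
7 | (2R,3S)-3-(4-acetoxyphenyl)oxirane-2-carbaldehyde | O=C[C@@H]1O[C@H]1c1ccc(OC(C)=O)cc1 | intermediate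
8 | 3-hydroxy-5-methoxy-2-prenylphenyl hydrogen phenylboronate | COc1cc(O)c(CC=C(C)C)c(OB(O)c2ccccc2)c1 | intermediate
9 | (4S)-4-[(2S,3S)-3-(4-acetoxyphenyl)oxiran-2-yl]-5-methoxy-2-phenyl-8-prenyl-4H-1,3,2-benzodioxaborinin-7-ol | COc1cc(O)c(CC=C(C)C)c2c1[C@H](OB(c1ccccc1)O2)[C@@H]1O[C@H]1c1ccc(OC(C)=O)cc1 | intermediate
10 | (2R,3S,4S)-2-(4-acetoxyphenyl)-7-hydroxy-5-methoxy-8-prenylchroman-3,4-diyl phenylboronate | COc1cc(O)c(CC=C(C)C)c2c1[C@@H]1OB(c3ccccc3)O[C@@H]1[C@@H](c1ccc(OC(C)=O)cc1)O2 | intermediate
11 | 5-O-methyl-8-prenylafzelechin-4β-ol | COc1cc(O)c(CC=C(C)C)c2c1[C@H](O)[C@H](O)[C@@H](c1ccc(O)cc1)O2 | target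

**Step count**
- Total step count: 5.
- Longest linear sequence: 4 (4 → 6 → 7 → 10 → 11).

**Three steps most likely to fail**

Step 4 (cascade annulation). The risks are that 9 does not rearrange, that 10 ionises at C4 and is captured by 3, or that a second annulation occurs at C6. The fallback sets out from 3 and 7 and makes the two bonds one at a time on a different template. Ti(OiPr)4 in toluene converts 3 into the triisopropoxytitanium phenolate F1. F1 adds to 7 ortho- and anti-selectively (Casiraghi-type metal-phenolate hydroxyalkylation) and gives, after aqueous work-up, the epoxy-saligenol F2. Catalytic PPTS in CH2Cl2 at 0 °C closes the pyran 6-endo to the 4'-O-acetyl flavan-3,4-diol F3. Condensation of F3 with PhB(OH)2 over 4 Å sieves comes back to the route at 10.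

Step 1 (C2 versus C4 prenylation, bis-prenylation, chroman formation). The fallback sets out from 1 and replaces electrophilic substitution by directed ortho-metalation. NaH/MOMCl in DMF gives the bis-MOM ether F4. n-BuLi in THF at 0 °C deprotonates between the two OMOM groups to the 2-lithio arene F5. Prenyl bromide then gives the prenylated bis-MOM ether F6. Catalytic HCl in MeOH at rt removes both MOM groups and comes back to the route at 3.

Step 5 (base-sensitive leucoanthocyanidin, incomplete boron removal). The fallback sets out from 10 and removes the two groups separately under neutral conditions. Immobilised Candida antarctica lipase B with n-BuOH in MTBE at 35 °C deacetylates while C4–O is still locked in the boronate, giving the 4'-phenol boronate F7. Pinacol (1.5 equiv) in Et2O at rt then takes over the boron and comes back to the route at 11.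

**Further compounds**
F1 | step 4 | triisopropoxytitanium 3-hydroxy-5-methoxy-2-prenylphenolate | COc1cc(O)c(CC=C(C)C)c(O[Ti](OC(C)C)(OC(C)C)OC(C)C)c1
F2 | step 4 | 4-[(2S,3S)-3-[(S)-(2,4-dihydroxy-6-methoxy-3-prenylphenyl)(hydroxy)methyl]oxiran-2-yl]phenyl acetate | COc1cc(O)c(CC=C(C)C)c(O)c1[C@H](O)[C@@H]1O[C@H]1c1ccc(OC(C)=O)cc1
F3 | step 4 | (2R,3S,4S)-4'-O-acetyl-5-O-methyl-8-prenylafzelechin-4β-ol | COc1cc(O)c(CC=C(C)C)c2c1[C@H](O)[C@H](O)[C@@H](c1ccc(OC(C)=O)cc1)O2
F4 | step 1 | 1-methoxy-3,5-bis(methoxymethoxy)benzene | COCOc1cc(OC)cc(OCOC)c1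
F5 | step 1 | 4-methoxy-2,6-bis(methoxymethoxy)phenyllithium | [Li]c1c(OCOC)cc(OC)cc1OCOC
F6 | step 1 | 5-methoxy-1,3-bis(methoxymethoxy)-2-(3-methylbut-2-en-1-yl)benzene | COCOc1cc(OC)cc(OCOC)c1CC=C(C)C
F7 | step 5 | (2R,3S,4S)-7-hydroxy-2-(4-hydroxyphenyl)-5-methoxy-8-prenylchroman-3,4-diyl phenylboronate | COc1cc(O)c(CC=C(C)C)c2c1[C@@H]1OB(c3ccccc3)O[C@@H]1[C@@H](c1ccc(O)cc1)O2
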